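(The numbers of this flask are those of an exercise.)

**Two exits.** In the long run the starting material in these flasks has two ways out, product and quenched substrate. So I compared the two rates at one moment, each per unit of starting material, and built the flask up one step at a time.

all flasks: starting material 0.13 M; coupling partner 0.130 M (fed, over 80 s); free catalyst 2.0 mM; time 3.0 min

| charge | protic impurity |
|---|---|
| spring | 0.0600 M |
| autumn | 0.200 M |
| noon | 0.600 M |
| midnight | 2.00 M |

    catalyst intermediate B ⇌ free catalyst + product (K1 = 0.39 M, k1 = 80.7 /min)
    coupling partner + free catalyst ⇌ catalyst intermediate A (K2 = 160 /M, k2 = 2500 /M/min)
    starting material + catalyst intermediate A ⇌ catalyst intermediate B (K3 = 3.5 /M, k3 = 226 /M/min)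
    starting material + protic impurity → quenched substrate (k4 = 1.01 /M/min)

* amount of product at the end, in percent of the starting material charged for spring, autumn, noon, midnight, in this order
* the course of these numbers from the first flask to the last (falls, then rises / falls all the way / hardly changes / rises all the way / rises, then falls)

- "hardly changes" means that all values lie within two and a half points (for a concentration: within two and a half percent of the largest)
- run time (spring): 3.0 min

**Main step.** I took the catalyst to sit as catalyst intermediate A, its resting state, from the start of the feed of coupling partner. Starting material then goes forward at the rate constant of its step with intermediate A times the catalyst charge, 0.452 /min. By itself that gave 74.2% of the charge as product in 3.0 min.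

**Way back.** Catalyst intermediate B goes on to product at 80.7 /min and returns to intermediate A and starting material at 64.6 /min, so in my reckoning a fraction 0.556 of its visits get through. That leaves 0.251 /min, which I called the net coupling rate: the fraction of the starting material becoming product per minute while the catalyst rests as intermediate A. In my reckoning the product at the end dropped to 52.9% of the charge.

**Quench added.** With the impurity held at its charge, the quench runs at 0.0606 /min in spring, 0.202 /min in autumn, 0.606 /min at noon and 2.02 /min at midnight. Both exits scale with the starting material, so in my reckoning their split did not drift as it ran down. In spring the net coupling rate is larger than the quench, while at midnight it is smaller. The product's share of what is used is the net coupling rate over the sum of the two rates: 80.6% in spring and 11.1% at midnight. Multiplying each share by the part used up in the time, my row was 48.9%, 41.2%, 27.1% and 11.0%. Setting these steps side by side, the course I committed to was falls all the way.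

**The forecast.** The forecast gave 38%, 32%, 21% and 7%, with the course falls all the way, on the ground that “it takes an ever larger share of the starting material and the product falls steadily”. It differed from my row, standing lower: in spring, 38% against my 48.9%.

**The result.** The flasks gave 38.2%, 32.6%, 21.1% and 7.03%, and the course was falls all the way. The forecast held within its margin on the row and on the shape, and my row ran high.

**What it means.** Product and quenched substrate draw on one charge, so I held the share given by the net coupling rate of 0.251 /min against the flasks. In spring, product over product plus quenched substrate stood at 76.7% at the end, against my share of 80.6%. At midnight, with 0.20% of the starting material left, the same ratio stood at 7.05%, against my 11.1%. With the quench taken away, the midnight flask gave 40.8% of product instead of 7.03%, and the change from spring to midnight went from −31 percentage points to 0 points.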